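Every dihydrobenzofuran of the target shows one benzo pattern: O1 on C7a, oxygen on C6, hydrogen on C5 and C7, a single carbon substituent on C4. The plan cuts C3a–C7a, C4–C5 and C6–C7 in the unit that carries ring D (the 3,5-dioxygenated phenyl on C3). One rhodium-catalysed (2+2+2) cyclotrimerisation forms these three bonds and closes the benzene ring, the dihydrofuran and a sacrificial oxasilole. Its precursor is an acyclic triyne whose two stereocentres are already set: a terminal ynol ether on the C2 oxygen, the C3 alkyne, and a benzyloxyalkyne held by a CH2–O–Si bridge. Desilylation and oxidation give a C4 aldehyde that restarts the sequence twice, with alternating absolute sense; olefination and debenzylation finish.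

Key step: step 9

Conventions: Bn = benzyl, TBS = tert-butyldimethylsilyl, Ms = methanesulfonyl. Ring atoms are numbered as in 2,3-dihydrobenzofuran (O1, C2, C3, C3a, C4–C7, C7a). Unit C is the dihydrobenzofuran bearing ring D, unit B the central one, unit A the one bearing the styryl group. [C] = (2R,3R)-6-(benzyloxy)-2-[4-(benzyloxy)phenyl]-3-[3,5-bis(benzyloxy)phenyl]-2,3-dihydrobenzofuran-4-yl. [BC] = (2S,3S)-6-(benzyloxy)-2-[4-(benzyloxy)phenyl]-3-[C]-2,3-dihydrobenzofuran-4-yl.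

Configuration read from the target: unit C is 2R,3R, unit B is 2S,3S, unit A is 2R,3R. All three are trans and the alkene is E. Unit B has the opposite spatial sense, so the second cycle needs the antipodal ligand.

Design choices:
- All ten phenolic oxygens travel as benzyl ethers.
- The three C6 oxygens enter as a benzyloxyalkyne, so no methyl or ethyl aryl ether has to be cleaved from an acid-sensitive stilbene–dihydrobenzofuran at the end.
- Each carbinol centre comes from one direct asymmetric alkynylation.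
- Each benzylic mesylate is made and consumed in one flask.

Assumption: (R)-BINOL with Ti(OiPr)4 is taken to deliver an alkynylzinc to the Re face of an aryl aldehyde, as it does dialkylzincs. The sense would be checked on the first propargylic alcohol by Mosher ester analysis, and the ligand antipodes exchanged throughout if it proved opposite.

Step 1
Reactants: 1 benzyl alcohol; 2 trichloroethylene
Product: 3 benzyl (E)-1,2-dichlorovinyl ether
Conditions: KH (1.1 equiv), THF, 0 °C; 2 (1.1 equiv), −50 °C to rt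
Reagents that add atoms: none
Why: First stage of the Greene ynol ether synthesis, in which the potassium alkoxide adds trans to dichloroacetylene released from 2 by base and the vinyl anion is protonated by more 2, which should give a stable, purifiable dichlorovinyl ether.

Step 2
Reactants: 3 benzyl (E)-1,2-dichlorovinyl ether; 4 dichlorodiisopropylsilane
Product: 6 [(benzyloxy)ethynyl](chloro)diisopropylsilane, via lithium benzyloxyacetylide 5 (not isolated)
Conditions: n-BuLi (2.05 equiv), THF, −78 °C; cannulated into 4 (1.5 equiv), THF, −78 to 0 °C; excess 4 stripped in vacuo below rt, pentane, filtered under Ar, used crude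
Reagents that add atoms: n-butyllithium, [Li]CCCC (lithium stays only in 5)
Why: Second stage of the Greene sequence (dehydrochlorination, then chlorine–lithium exchange) followed by nucleophilic substitution at silicon, which should stop at the monochloride because 4 is in excess and its isopropyl groups retard a second displacement.

Step 3
Reactants: 7 3,4-bis(benzyloxy)benzyl chloride; 8 triethyl phosphite
Product: 9 diethyl [3,4-bis(benzyloxy)benzyl]phosphonate
Conditions: 8 (neat, 3 equiv), 130 °C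
Reagents that add atoms: none
Why: Michaelis–Arbuzov reaction, in which the phosphite displaces the primary benzylic chloride and chloride dealkylates the phosphonium ion under neutral conditions that leave benzyl ethers alone.

Step 4
Reactants: 10 3,5-bis(benzyloxy)benzaldehyde; 11 tert-butyldimethyl(prop-2-yn-1-yloxy)silane
Product: 12 (S)-1-[3,5-bis(benzyloxy)phenyl]-4-[(tert-butyldimethylsilyl)oxy]but-2-yn-1-ol
Conditions: 11 (2.2 equiv), Et2Zn (2 equiv), toluene, reflux; (R)-BINOL (20 mol %), Ti(OiPr)4 (50 mol %), Et2O, rt; then 10, rt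
Reagents that add atoms: none
Why: BINOL–titanium-catalysed enantioselective alkynylzinc addition, a reaction at its best with aromatic aldehydes, in which the (R)-ligand should guide the acetylide to the Re face of 10 and so set the S carbinol centre that is later relayed to C3 of unit C.

Step 5
Reactants: 12 (S)-propargylic alcohol; 13 4-(benzyloxy)benzaldehyde
Product: 16 (1R,2R)-1-[4-(benzyloxy)phenyl]-2-[3,5-bis(benzyloxy)phenyl]-5-[(tert-butyldimethylsilyl)oxy]pent-3-yn-1-ol (anti), via mesylate 14 (not isolated), via allenylzinc mesylate 15 (not isolated)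
Conditions: n-BuLi (1.0 equiv), THF, −78 °C; MsCl (1.05 equiv), −78 to −40 °C; then 13 (1.2 equiv), Pd(OAc)2 (5 mol %), PPh3 (5 mol %), Et2Zn (3 equiv), −78 to −20 °C
Reagents that add atoms: methanesulfonyl chloride, CS(=O)(=O)Cl (stays only in 14 and 15); diethylzinc, CC[Zn]CC (zinc stays only in 15)
Why: Marshall propargylation, in which zerovalent palladium displaces the mesylate in anti SN2' fashion, Et2Zn converts the allenylpalladium into the (M)-allenylzinc 15, and 15 adds to 13 through a cyclic SE2' transition state, so that the future C3 forms with net inversion of the carbinol carbon of 12 and the future C2 forms anti to it, while the labile benzylic mesylate is never isolated.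

Step 6
Reactants: 16 anti-homopropargylic alcohol; 2 trichloroethylene
Product: 19 ethynyl ether of 16 with the (1R,2R) centres and the TBS ether retained, via dichlorovinyl ether 17 (not isolated), via lithium alkynyl ether 18 (not isolated)
Conditions: KH (1.2 equiv), THF, 0 °C; 2 (1.2 equiv), −50 °C to rt; then n-BuLi (2.2 equiv), −78 to −40 °C; MeOH, −78 °C
Reagents that add atoms: n-butyllithium, [Li]CCCC (lithium stays only in 18)
Why: One-flask Greene ynol ether synthesis (alkoxide addition to dichloroacetylene, dehydrochlorination, chlorine–lithium exchange, protonation), which leaves the C–O bond and both stereocentres untouched because n-BuLi is limited to what the vinyl chloride consumes at −78 °C, where these reactions outrun abstraction of the hindered C–H next to the alkyne.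

Step 7
Reactants: 19 TBS-protected ynol ether
Product: 20 (4R,5R)-5-[4-(benzyloxy)phenyl]-4-[3,5-bis(benzyloxy)phenyl]-5-(ethynyloxy)pent-2-yn-1-ol
Conditions: TBAF (1.1 equiv), THF, 0 °C
Reagents that add atoms: none
Why: Fluoride cleavage of a primary silyl ether, chosen because ynol ethers are sensitive to acid but not to fluoride, with short contact at 0 °C to avoid propargyl–allenyl isomerisation.

Step 8
Reactants: 20 propargylic alcohol; 6 [(benzyloxy)ethynyl](chloro)diisopropylsilane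
Product: 21 triyne, the [(benzyloxy)ethynyl]diisopropylsilyl ether of 20 (4R,5R)
Conditions: 6 (1.3 equiv), imidazole (2.5 equiv), CH2Cl2, 0 °C to rt; Et3N-deactivated silica
Reagents that add atoms: none
Why: Silyl ether formation by substitution at silicon on an unhindered primary alcohol under non-acidic conditions that keep both ynol ethers intact, the isopropyl groups making the tether stable to chromatography.

Step 9
Reactants: 21 triyne
Product: 22 (2R,3R)-6-(benzyloxy)-2-[4-(benzyloxy)phenyl]-3-[3,5-bis(benzyloxy)phenyl]-2,3-dihydrobenzofuran bridged from C4 to C5 by CH2–O–Si(iPr)2 (CH2 on C4 and Si on C5)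
Conditions: [Rh(cod)2]BF4 (5 mol %), rac-BINAP (5 mol %), activated with H2 then Ar, 4 Å MS, CH2Cl2, slow addition of 21 (final 0.01 M), rt
Reagents that add atoms: none
Why: Monovalent rhodium freed from cod binds two neighbouring alkynes of 21 and couples them oxidatively to a rhodacyclopentadiene, the remaining tethered alkyne inserts, and reductive elimination releases the arene; this is the established rhodium-catalysed intramolecular (2+2+2) cyclotrimerisation of tethered triynes, known separately for ynol-ether-linked 1,6-diynes and for silyl-ether-linked diynes. The dihydrofuran closes through C3a–C7a as the five-membered ring fused to the metallacycle of the O1–C2–C3-linked 1,6-diyne, the oxasilole closes likewise through C4–C5 across the CH2–O–Si link, and the benzene ring closes in the final reductive elimination that completes the six-carbon circuit with C6–C7. No stereocentre is created, and C2 and C3 take part in no bond change, so the anti relationship of 16 appears as the trans relationship of 22. The step needs regioselectivity (oxygen on C6, silicon on C5, hydrogen on C7) and chemoselectivity (ring closure before oligomerisation, hydration, [3,3] shift or retro-ene loss of ketene from the two benzylic ynol ethers). The first is fixed by the two three-atom tethers, which allow only one way of joining the six alkyne carbons, and the second is served by dilution, dry solvent and a cationic catalyst that turns over at room temperature, well below the range near 60 °C in which benzyl alkynyl ethers rearrange.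

Step 10
Reactants: 22 oxasilole-bridged dihydrobenzofuran
Product: 23 [C]-methanol, i.e. [(2R,3R)-6-(benzyloxy)-2-[4-(benzyloxy)phenyl]-3-[3,5-bis(benzyloxy)phenyl]-2,3-dihydrobenzofuran-4-yl]methanol
Conditions: TBAF (1 M in THF, 4 equiv), THF, 60 °C
Reagents that add atoms: none
Why: Fluoride-induced protodesilylation of a benzoxasilole, in which a pentacoordinate silicate releases the aryl carbon (stabilised by the ortho oxygen) to a proton from the water in TBAF and the Si–O bond is cleaved as well, leaving C5–H and C4–CH2OH.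

Step 11
Reactants: 23 [C]-methanol
Product: 24 [C]-carbaldehyde
Conditions: MnO2 (15 equiv), CH2Cl2, rt
Reagents that add atoms: none
Why: MnO2 oxidation of a benzylic alcohol, which stops at the aldehyde and leaves benzyl ethers and the C2 and C3 centres untouched.

Step 12
Reactants: 24 [C]-carbaldehyde; 11 tert-butyldimethyl(prop-2-yn-1-yloxy)silane
Product: 25 (S)-1-[C]-4-[(tert-butyldimethylsilyl)oxy]but-2-yn-1-ol
Conditions: 11 (3 equiv), Et2Zn (3 equiv), toluene, reflux; (S)-BINOL (20 mol %), Ti(OiPr)4 (50 mol %), Et2O, rt; then 24, rt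
Reagents that add atoms: none
Why: The same BINOL–titanium-catalysed alkynylzinc addition with the (S)-ligand, so that the acetylide should attack the Si face of the ortho-substituted aldehyde; the new centre is S by the CIP rules because [C] outranks the alkynyl group, yet has the opposite spatial sense to 12, and a minor diastereomer can be removed by chromatography.

Step 13
Reactants: 25 (S)-propargylic alcohol; 13 4-(benzyloxy)benzaldehyde
Product: 28 (1S,2R)-1-[4-(benzyloxy)phenyl]-2-[C]-5-[(tert-butyldimethylsilyl)oxy]pent-3-yn-1-ol (anti), via mesylate 26 (not isolated), via allenylzinc mesylate 27 (not isolated)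
Conditions: n-BuLi (1.0 equiv), THF, −78 °C; MsCl (1.05 equiv), −78 to −40 °C; then 13 (1.5 equiv), Pd(OAc)2 (5 mol %), PPh3 (5 mol %), Et2Zn (3 equiv), −78 to −20 °C
Reagents that add atoms: methanesulfonyl chloride, CS(=O)(=O)Cl (stays only in 26 and 27); diethylzinc, CC[Zn]CC (zinc stays only in 27)
Why: Marshall propargylation as in step 5, where anti SN2' attack of zerovalent palladium, transmetallation to the (P)-allenylzinc 27 and cyclic SE2' addition to 13 should deliver C3 of unit B with net inversion and C2 anti to it, which is the 2S,3S series.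

Step 14
Reactants: 28 anti-homopropargylic alcohol; 2 trichloroethylene
Product: 31 ethynyl ether of 28 with the (1S,2R) centres and the TBS ether retained, via dichlorovinyl ether 29 (not isolated), via lithium alkynyl ether 30 (not isolated)
Conditions: KH (1.2 equiv), THF, 0 °C; 2 (1.2 equiv), −50 °C to rt; then n-BuLi (2.2 equiv), −78 to −40 °C; MeOH, −78 °C
Reagents that add atoms: n-butyllithium, [Li]CCCC (lithium stays only in 30)
Why: One-flask Greene ynol ether synthesis as in step 6, which breaks no bond at a stereocentre and in which the doubly benzylic C–H bonds of unit C are too hindered and too weakly acidic to compete at −78 °C.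

Step 15
Reactants: 31 TBS-protected ynol ether
Product: 32 (4R,5S)-5-[4-(benzyloxy)phenyl]-4-[C]-5-(ethynyloxy)pent-2-yn-1-ol
Conditions: TBAF (1.1 equiv), THF, 0 °C
Reagents that add atoms: none
Why: Fluoride cleavage of the primary silyl ether, to which the ynol ether and the benzyl ethers are inert.

Step 16
Reactants: 32 propargylic alcohol; 6 [(benzyloxy)ethynyl](chloro)diisopropylsilane
Product: 33 triyne, the [(benzyloxy)ethynyl]diisopropylsilyl ether of 32 (4R,5S)
Conditions: 6 (1.3 equiv), imidazole (2.5 equiv), CH2Cl2, 0 °C to rt; Et3N-deactivated silica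
Reagents that add atoms: none
Why: Silyl ether formation on a primary alcohol under non-acidic conditions, as in step 8.

Step 17
Reactants: 33 triyne
Product: 34 (2S,3S)-6-(benzyloxy)-2-[4-(benzyloxy)phenyl]-3-[C]-2,3-dihydrobenzofuran bridged from C4 to C5 by CH2–O–Si(iPr)2 (CH2 on C4 and Si on C5)
Conditions: [Rh(cod)2]BF4 (10 mol %), rac-BINAP (10 mol %), activated with H2 then Ar, 4 Å MS, CH2Cl2 (0.01 M), rt
Reagents that add atoms: none
Why: Rhodium-catalysed intramolecular (2+2+2) cyclotrimerisation as in step 9, with regiochemistry again dictated by the two tethers and no stereocentre made or disturbed.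

Step 18
Reactants: 34 oxasilole-bridged bis(dihydrobenzofuran)
Product: 35 [BC]-methanol
Conditions: TBAF (1 M in THF, 4 equiv), THF, 60 °C
Reagents that add atoms: none
Why: Fluoride-induced protodesilylation of the benzoxasilole as in step 10, leaving C5–H and C4–CH2OH on unit B.

Step 19
Reactants: 35 [BC]-methanol
Product: 36 [BC]-carbaldehyde
Conditions: MnO2 (15 equiv), CH2Cl2, rt
Reagents that add atoms: none
Why: Selective MnO2 oxidation of the benzylic alcohol to the aldehyde.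

Step 20
Reactants: 36 [BC]-carbaldehyde; 11 tert-butyldimethyl(prop-2-yn-1-yloxy)silane
Product: 37 (R)-1-[BC]-4-[(tert-butyldimethylsilyl)oxy]but-2-yn-1-ol
Conditions: 11 (3 equiv), Et2Zn (3 equiv), toluene, reflux; (R)-BINOL (20 mol %), Ti(OiPr)4 (50 mol %), Et2O, rt; then 36, rt
Reagents that add atoms: none
Why: BINOL–titanium-catalysed alkynylzinc addition with the (R)-ligand again, which should direct attack to the Re face and set a centre of the same spatial sense as in 12 (R by the CIP rules because [BC] outranks the alkynyl group), a minor diastereomer being separable.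

Step 21
Reactants: 37 (R)-propargylic alcohol; 13 4-(benzyloxy)benzaldehyde
Product: 40 (1R,2S)-1-[4-(benzyloxy)phenyl]-2-[BC]-5-[(tert-butyldimethylsilyl)oxy]pent-3-yn-1-ol (anti), via mesylate 38 (not isolated), via allenylzinc mesylate 39 (not isolated)
Conditions: n-BuLi (1.0 equiv), THF, −78 °C; MsCl (1.05 equiv), −78 to −40 °C; then 13 (1.5 equiv), Pd(OAc)2 (5 mol %), PPh3 (5 mol %), Et2Zn (3 equiv), −78 to −20 °C
Reagents that add atoms: methanesulfonyl chloride, CS(=O)(=O)Cl (stays only in 38 and 39); diethylzinc, CC[Zn]CC (zinc stays only in 39)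
Why: Marshall propargylation through the (M)-allenylzinc 39, with anti SN2' displacement and cyclic SE2' addition setting C3 of unit A by net inversion and C2 anti to it, which is the 2R,3R series.

Step 22
Reactants: 40 anti-homopropargylic alcohol; 2 trichloroethylene
Product: 43 ethynyl ether of 40 with the (1R,2S) centres and the TBS ether retained, via dichlorovinyl ether 41 (not isolated), via lithium alkynyl ether 42 (not isolated)
Conditions: KH (1.2 equiv), THF, 0 °C; 2 (1.2 equiv), −50 °C to rt; then n-BuLi (2.2 equiv), −78 to −40 °C; MeOH, −78 °C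
Reagents that add atoms: n-butyllithium, [Li]CCCC (lithium stays only in 42)
Why: One-flask Greene ynol ether synthesis as in steps 6 and 14, with no bond to a stereocentre broken.

Step 23
Reactants: 43 TBS-protected ynol ether
Product: 44 (4S,5R)-5-[4-(benzyloxy)phenyl]-4-[BC]-5-(ethynyloxy)pent-2-yn-1-ol
Conditions: TBAF (1.1 equiv), THF, 0 °C
Reagents that add atoms: none
Why: Fluoride cleavage of the primary silyl ether in the presence of a fluoride-stable ynol ether.

Step 24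
Reactants: 44 propargylic alcohol; 6 [(benzyloxy)ethynyl](chloro)diisopropylsilane
Product: 45 triyne, the [(benzyloxy)ethynyl]diisopropylsilyl ether of 44 (4S,5R)
Conditions: 6 (1.3 equiv), imidazole (2.5 equiv), CH2Cl2, 0 °C to rt; Et3N-deactivated silica
Reagents that add atoms: none
Why: Silyl ether formation on a primary alcohol under non-acidic conditions.

Step 25
Reactants: 45 triyne
Product: 46 (2R,3R)-6-(benzyloxy)-2-[4-(benzyloxy)phenyl]-3-[BC]-2,3-dihydrobenzofuran bridged from C4 to C5 by CH2–O–Si(iPr)2 (CH2 on C4 and Si on C5)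
Conditions: [Rh(cod)2]BF4 (10 mol %), rac-BINAP (10 mol %), activated with H2 then Ar, 4 Å MS, CH2Cl2 (0.01 M), rt
Reagents that add atoms: none
Why: Rhodium-catalysed intramolecular (2+2+2) cyclotrimerisation, tether-controlled as in steps 9 and 17 and without effect on the six stereocentres present.

Step 26
Reactants: 46 oxasilole-bridged tris(dihydrobenzofuran)
Product: 47 [(2R,3R)-6-(benzyloxy)-2-[4-(benzyloxy)phenyl]-3-[BC]-2,3-dihydrobenzofuran-4-yl]methanol
Conditions: TBAF (1 M in THF, 4 equiv), THF, 60 °C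
Reagents that add atoms: none
Why: Fluoride-induced protodesilylation of the benzoxasilole, leaving C5–H and C4–CH2OH on unit A.

Step 27
Reactants: 47 benzylic alcohol
Product: 48 (2R,3R)-6-(benzyloxy)-2-[4-(benzyloxy)phenyl]-3-[BC]-2,3-dihydrobenzofuran-4-carbaldehyde
Conditions: MnO2 (15 equiv), CH2Cl2, rt
Reagents that add atoms: none
Why: Selective MnO2 oxidation of the benzylic alcohol to the aldehyde.

Step 28
Reactants: 48 aldehyde; 9 diethyl [3,4-bis(benzyloxy)benzyl]phosphonate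
Product: 49 (2R,3R)-6-(benzyloxy)-2-[4-(benzyloxy)phenyl]-3-[BC]-4-{(E)-2-[3,4-bis(benzyloxy)phenyl]ethenyl}-2,3-dihydrobenzofuran (decabenzyl ether of the target)
Conditions: 9 (1.5 equiv), KOtBu (1.4 equiv), THF, 0 °C; then 48, 0 °C to rt
Reagents that add atoms: none
Why: Horner–Wadsworth–Emmons olefination with a semi-stabilised benzylic phosphonate anion, whose reversible addition to an aryl aldehyde should lead to the E-stilbene, the doubly benzylic C–H bonds being too weakly acidic to epimerise.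

Step 29
Reactants: 49 decabenzyl ether
Product: 50 target CNP0099535.1
Conditions: BCl3 (30 equiv), pentamethylbenzene (40 equiv), CH2Cl2, −78 °C; CHCl3/MeOH quench at −78 °C, aqueous work-up; Sephadex LH-20
Reagents that add atoms: none
Why: Lewis-acid debenzylation with a non-basic cation scavenger, in which BCl3 activates each aryl benzyl ether at −78 °C and pentamethylbenzene captures the benzyl cation, so that the alkene is not reduced as it would be by hydrogenolysis, the freed resorcinol rings are not C-benzylated, and each C2–O1 bond loses its donor assistance as soon as the para oxygen has become a dichloroborate, no stereocentre being touched.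

Compound list
1 | benzyl alcohol | OCc1ccccc1 | starting material
2 | trichloroethylene | ClC=C(Cl)Cl | starting material
3 | benzyl (E)-1,2-dichlorovinyl ether | Cl/C=C(/Cl)OCc1ccccc1 | intermediate
4 | dichlorodiisopropylsilane | CC(C)[Si](Cl)(Cl)C(C)C | starting material
5 | lithium benzyloxyacetylide | [Li]C#COCc1ccccc1 | intermediate
6 | [(benzyloxy)ethynyl](chloro)diisopropylsilane | CC(C)[Si](Cl)(C(C)C)C#COCc1ccccc1 | intermediate
7 | 3,4-bis(benzyloxy)benzyl chloride | ClCc1ccc(OCc2ccccc2)c(OCc2ccccc2)c1 | starting material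
8 | triethyl phosphite | CCOP(OCC)OCC | starting material
9 | diethyl [3,4-bis(benzyloxy)benzyl]phosphonate | CCOP(=O)(Cc1ccc(OCc2ccccc2)c(OCc2ccccc2)c1)OCC | intermediate
10 | 3,5-bis(benzyloxy)benzaldehyde | O=Cc1cc(OCc2ccccc2)cc(OCc2ccccc2)c1 | starting material
11 | tert-butyldimethyl(prop-2-yn-1-yloxy)silane | C#CCO[Si](C)(C)C(C)(C)C | starting material
12 | (S)-1-[3,5-bis(benzyloxy)phenyl]-4-(TBSO)but-2-yn-1-ol | O[C@@H](c8cc(OCc9ccccc9)cc(OCc9ccccc9)c8)C#CCO[Si](C)(C)C(C)(C)C | intermediate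
13 | 4-(benzyloxy)benzaldehyde | O=Cc1ccc(OCc2ccccc2)cc1 | starting material
14 | (S)-methanesulfonate of 12 | CS(=O)(=O)O[C@@H](c8cc(OCc9ccccc9)cc(OCc9ccccc9)c8)C#CCO[Si](C)(C)C(C)(C)C | intermediate
15 | (M)-allenylzinc methanesulfonate ArCH=C=C(CH2OTBS)ZnOMs, Ar = 3,5-bis(benzyloxy)phenyl | [H]C(c8cc(OCc9ccccc9)cc(OCc9ccccc9)c8)=[C@]=C([Zn]OS(C)(=O)=O)CO[Si](C)(C)C(C)(C)C | intermediate
16 | (1R,2R)-1-[4-(benzyloxy)phenyl]-2-[3,5-bis(benzyloxy)phenyl]-5-(TBSO)pent-3-yn-1-ol | O[C@@H](c8ccc(OCc9ccccc9)cc8)[C@H](c8cc(OCc9ccccc9)cc(OCc9ccccc9)c8)C#CCO[Si](C)(C)C(C)(C)C | intermediate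
17 | (E)-1,2-dichlorovinyl ether of 16 | Cl/C=C(/Cl)O[C@@H](c8ccc(OCc9ccccc9)cc8)[C@H](c8cc(OCc9ccccc9)cc(OCc9ccccc9)c8)C#CCO[Si](C)(C)C(C)(C)C | intermediate
18 | lithium acetylide of 19 | [Li]C#CO[C@@H](c8ccc(OCc9ccccc9)cc8)[C@H](c8cc(OCc9ccccc9)cc(OCc9ccccc9)c8)C#CCO[Si](C)(C)C(C)(C)C | intermediate
19 | ethynyl ether of 16 | C#CO[C@@H](c8ccc(OCc9ccccc9)cc8)[C@H](c8cc(OCc9ccccc9)cc(OCc9ccccc9)c8)C#CCO[Si](C)(C)C(C)(C)C | intermediate
20 | (4R,5R)-5-[4-(benzyloxy)phenyl]-4-[3,5-bis(benzyloxy)phenyl]-5-(ethynyloxy)pent-2-yn-1-ol | C#CO[C@@H](c8ccc(OCc9ccccc9)cc8)[C@H](c8cc(OCc9ccccc9)cc(OCc9ccccc9)c8)C#CCO | intermediate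
21 | triyne, [(benzyloxy)ethynyl]diisopropylsilyl ether of 20 | C#CO[C@@H](c8ccc(OCc9ccccc9)cc8)[C@H](c8cc(OCc9ccccc9)cc(OCc9ccccc9)c8)C#CCO[Si](C(C)C)(C(C)C)C#COCc9ccccc9 | intermediate
22 | (2R,3R)-dihydrobenzofuran of unit C with C4–CH2–O–Si(iPr)2–C5 bridge | C(c9ccccc9)Oc1cc2c(c3c1[Si](C(C)C)(C(C)C)OC3)[C@@H](c8cc(OCc9ccccc9)cc(OCc9ccccc9)c8)[C@H](c8ccc(OCc9ccccc9)cc8)O2 | intermediate
23 | [C]-methanol | OCc1cc(OCc9ccccc9)cc2c1[C@@H](c8cc(OCc9ccccc9)cc(OCc9ccccc9)c8)[C@H](c8ccc(OCc9ccccc9)cc8)O2 | intermediate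
24 | [C]-carbaldehyde | O=Cc1cc(OCc9ccccc9)cc2c1[C@@H](c8cc(OCc9ccccc9)cc(OCc9ccccc9)c8)[C@H](c8ccc(OCc9ccccc9)cc8)O2 | intermediate
25 | (S)-1-[C]-4-(TBSO)but-2-yn-1-ol | O[C@H](c1cc(OCc9ccccc9)cc2c1[C@@H](c8cc(OCc9ccccc9)cc(OCc9ccccc9)c8)[C@H](c8ccc(OCc9ccccc9)cc8)O2)C#CCO[Si](C)(C)C(C)(C)C | intermediate
26 | (S)-methanesulfonate of 25 | CS(=O)(=O)O[C@H](c1cc(OCc9ccccc9)cc2c1[C@@H](c8cc(OCc9ccccc9)cc(OCc9ccccc9)c8)[C@H](c8ccc(OCc9ccccc9)cc8)O2)C#CCO[Si](C)(C)C(C)(C)C | intermediate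
27 | (P)-allenylzinc methanesulfonate [C]CH=C=C(CH2OTBS)ZnOMs | [H]C(c1cc(OCc9ccccc9)cc2c1[C@@H](c8cc(OCc9ccccc9)cc(OCc9ccccc9)c8)[C@H](c8ccc(OCc9ccccc9)cc8)O2)=[C@@]=C([Zn]OS(C)(=O)=O)CO[Si](C)(C)C(C)(C)C | intermediate
28 | (1S,2R)-1-[4-(benzyloxy)phenyl]-2-[C]-5-(TBSO)pent-3-yn-1-ol | O[C@H](c8ccc(OCc9ccccc9)cc8)[C@@H](c1cc(OCc9ccccc9)cc2c1[C@@H](c8cc(OCc9ccccc9)cc(OCc9ccccc9)c8)[C@H](c8ccc(OCc9ccccc9)cc8)O2)C#CCO[Si](C)(C)C(C)(C)C | intermediate
29 | (E)-1,2-dichlorovinyl ether of 28 | Cl/C=C(/Cl)O[C@H](c8ccc(OCc9ccccc9)cc8)[C@@H](c1cc(OCc9ccccc9)cc2c1[C@@H](c8cc(OCc9ccccc9)cc(OCc9ccccc9)c8)[C@H](c8ccc(OCc9ccccc9)cc8)O2)C#CCO[Si](C)(C)C(C)(C)C | intermediate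
30 | lithium acetylide of 31 | [Li]C#CO[C@H](c8ccc(OCc9ccccc9)cc8)[C@@H](c1cc(OCc9ccccc9)cc2c1[C@@H](c8cc(OCc9ccccc9)cc(OCc9ccccc9)c8)[C@H](c8ccc(OCc9ccccc9)cc8)O2)C#CCO[Si](C)(C)C(C)(C)C | intermediate
31 | ethynyl ether of 28 | C#CO[C@H](c8ccc(OCc9ccccc9)cc8)[C@@H](c1cc(OCc9ccccc9)cc2c1[C@@H](c8cc(OCc9ccccc9)cc(OCc9ccccc9)c8)[C@H](c8ccc(OCc9ccccc9)cc8)O2)C#CCO[Si](C)(C)C(C)(C)C | intermediate
32 | (4R,5S)-5-[4-(benzyloxy)phenyl]-4-[C]-5-(ethynyloxy)pent-2-yn-1-ol | C#CO[C@H](c8ccc(OCc9ccccc9)cc8)[C@@H](c1cc(OCc9ccccc9)cc2c1[C@@H](c8cc(OCc9ccccc9)cc(OCc9ccccc9)c8)[C@H](c8ccc(OCc9ccccc9)cc8)O2)C#CCO | intermediate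
33 | triyne, [(benzyloxy)ethynyl]diisopropylsilyl ether of 32 | C#CO[C@H](c8ccc(OCc9ccccc9)cc8)[C@@H](c1cc(OCc9ccccc9)cc2c1[C@@H](c8cc(OCc9ccccc9)cc(OCc9ccccc9)c8)[C@H](c8ccc(OCc9ccccc9)cc8)O2)C#CCO[Si](C(C)C)(C(C)C)C#COCc9ccccc9 | intermediate
34 | (2S,3S)-dihydrobenzofuran of unit B, 3-[C], with C4–CH2–O–Si(iPr)2–C5 bridge | C(c9ccccc9)Oc3cc4c(c5c3[Si](C(C)C)(C(C)C)OC5)[C@H](c1cc(OCc9ccccc9)cc2c1[C@@H](c8cc(OCc9ccccc9)cc(OCc9ccccc9)c8)[C@H](c8ccc(OCc9ccccc9)cc8)O2)[C@@H](c8ccc(OCc9ccccc9)cc8)O4 | intermediate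
35 | [BC]-methanol | OCc3cc(OCc9ccccc9)cc4c3[C@H](c1cc(OCc9ccccc9)cc2c1[C@@H](c8cc(OCc9ccccc9)cc(OCc9ccccc9)c8)[C@H](c8ccc(OCc9ccccc9)cc8)O2)[C@@H](c8ccc(OCc9ccccc9)cc8)O4 | intermediate
36 | [BC]-carbaldehyde | O=Cc3cc(OCc9ccccc9)cc4c3[C@H](c1cc(OCc9ccccc9)cc2c1[C@@H](c8cc(OCc9ccccc9)cc(OCc9ccccc9)c8)[C@H](c8ccc(OCc9ccccc9)cc8)O2)[C@@H](c8ccc(OCc9ccccc9)cc8)O4 | intermediate
37 | (R)-1-[BC]-4-(TBSO)but-2-yn-1-ol | O[C@@H](c3cc(OCc9ccccc9)cc4c3[C@H](c1cc(OCc9ccccc9)cc2c1[C@@H](c8cc(OCc9ccccc9)cc(OCc9ccccc9)c8)[C@H](c8ccc(OCc9ccccc9)cc8)O2)[C@@H](c8ccc(OCc9ccccc9)cc8)O4)C#CCO[Si](C)(C)C(C)(C)C | intermediate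
38 | (R)-methanesulfonate of 37 | CS(=O)(=O)O[C@@H](c3cc(OCc9ccccc9)cc4c3[C@H](c1cc(OCc9ccccc9)cc2c1[C@@H](c8cc(OCc9ccccc9)cc(OCc9ccccc9)c8)[C@H](c8ccc(OCc9ccccc9)cc8)O2)[C@@H](c8ccc(OCc9ccccc9)cc8)O4)C#CCO[Si](C)(C)C(C)(C)C | intermediate
39 | (M)-allenylzinc methanesulfonate [BC]CH=C=C(CH2OTBS)ZnOMs | [H]C(c3cc(OCc9ccccc9)cc4c3[C@H](c1cc(OCc9ccccc9)cc2c1[C@@H](c8cc(OCc9ccccc9)cc(OCc9ccccc9)c8)[C@H](c8ccc(OCc9ccccc9)cc8)O2)[C@@H](c8ccc(OCc9ccccc9)cc8)O4)=[C@]=C([Zn]OS(C)(=O)=O)CO[Si](C)(C)C(C)(C)C | intermediate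
40 | (1R,2S)-1-[4-(benzyloxy)phenyl]-2-[BC]-5-(TBSO)pent-3-yn-1-ol | O[C@@H](c8ccc(OCc9ccccc9)cc8)[C@H](c3cc(OCc9ccccc9)cc4c3[C@H](c1cc(OCc9ccccc9)cc2c1[C@@H](c8cc(OCc9ccccc9)cc(OCc9ccccc9)c8)[C@H](c8ccc(OCc9ccccc9)cc8)O2)[C@@H](c8ccc(OCc9ccccc9)cc8)O4)C#CCO[Si](C)(C)C(C)(C)C | intermediate
41 | (E)-1,2-dichlorovinyl ether of 40 | Cl/C=C(/Cl)O[C@@H](c8ccc(OCc9ccccc9)cc8)[C@H](c3cc(OCc9ccccc9)cc4c3[C@H](c1cc(OCc9ccccc9)cc2c1[C@@H](c8cc(OCc9ccccc9)cc(OCc9ccccc9)c8)[C@H](c8ccc(OCc9ccccc9)cc8)O2)[C@@H](c8ccc(OCc9ccccc9)cc8)O4)C#CCO[Si](C)(C)C(C)(C)C | intermediate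
42 | lithium acetylide of 43 | [Li]C#CO[C@@H](c8ccc(OCc9ccccc9)cc8)[C@H](c3cc(OCc9ccccc9)cc4c3[C@H](c1cc(OCc9ccccc9)cc2c1[C@@H](c8cc(OCc9ccccc9)cc(OCc9ccccc9)c8)[C@H](c8ccc(OCc9ccccc9)cc8)O2)[C@@H](c8ccc(OCc9ccccc9)cc8)O4)C#CCO[Si](C)(C)C(C)(C)C | intermediate
43 | ethynyl ether of 40 | C#CO[C@@H](c8ccc(OCc9ccccc9)cc8)[C@H](c3cc(OCc9ccccc9)cc4c3[C@H](c1cc(OCc9ccccc9)cc2c1[C@@H](c8cc(OCc9ccccc9)cc(OCc9ccccc9)c8)[C@H](c8ccc(OCc9ccccc9)cc8)O2)[C@@H](c8ccc(OCc9ccccc9)cc8)O4)C#CCO[Si](C)(C)C(C)(C)C | intermediate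
44 | (4S,5R)-5-[4-(benzyloxy)phenyl]-4-[BC]-5-(ethynyloxy)pent-2-yn-1-ol | C#CO[C@@H](c8ccc(OCc9ccccc9)cc8)[C@H](c3cc(OCc9ccccc9)cc4c3[C@H](c1cc(OCc9ccccc9)cc2c1[C@@H](c8cc(OCc9ccccc9)cc(OCc9ccccc9)c8)[C@H](c8ccc(OCc9ccccc9)cc8)O2)[C@@H](c8ccc(OCc9ccccc9)cc8)O4)C#CCO | intermediate
45 | triyne, [(benzyloxy)ethynyl]diisopropylsilyl ether of 44 | C#CO[C@@H](c8ccc(OCc9ccccc9)cc8)[C@H](c3cc(OCc9ccccc9)cc4c3[C@H](c1cc(OCc9ccccc9)cc2c1[C@@H](c8cc(OCc9ccccc9)cc(OCc9ccccc9)c8)[C@H](c8ccc(OCc9ccccc9)cc8)O2)[C@@H](c8ccc(OCc9ccccc9)cc8)O4)C#CCO[Si](C(C)C)(C(C)C)C#COCc9ccccc9 | intermediate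
46 | (2R,3R)-dihydrobenzofuran of unit A, 3-[BC], with C4–CH2–O–Si(iPr)2–C5 bridge | C(c9ccccc9)Oc5cc6c(c7c5[Si](C(C)C)(C(C)C)OC7)[C@@H](c3cc(OCc9ccccc9)cc4c3[C@H](c1cc(OCc9ccccc9)cc2c1[C@@H](c8cc(OCc9ccccc9)cc(OCc9ccccc9)c8)[C@H](c8ccc(OCc9ccccc9)cc8)O2)[C@@H](c8ccc(OCc9ccccc9)cc8)O4)[C@H](c8ccc(OCc9ccccc9)cc8)O6 | intermediate
47 | [(2R,3R)-6-(benzyloxy)-2-[4-(benzyloxy)phenyl]-3-[BC]-2,3-dihydrobenzofuran-4-yl]methanol | OCc5cc(OCc9ccccc9)cc6c5[C@@H](c3cc(OCc9ccccc9)cc4c3[C@H](c1cc(OCc9ccccc9)cc2c1[C@@H](c8cc(OCc9ccccc9)cc(OCc9ccccc9)c8)[C@H](c8ccc(OCc9ccccc9)cc8)O2)[C@@H](c8ccc(OCc9ccccc9)cc8)O4)[C@H](c8ccc(OCc9ccccc9)cc8)O6 | intermediate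
48 | (2R,3R)-6-(benzyloxy)-2-[4-(benzyloxy)phenyl]-3-[BC]-2,3-dihydrobenzofuran-4-carbaldehyde | O=Cc5cc(OCc9ccccc9)cc6c5[C@@H](c3cc(OCc9ccccc9)cc4c3[C@H](c1cc(OCc9ccccc9)cc2c1[C@@H](c8cc(OCc9ccccc9)cc(OCc9ccccc9)c8)[C@H](c8ccc(OCc9ccccc9)cc8)O2)[C@@H](c8ccc(OCc9ccccc9)cc8)O4)[C@H](c8ccc(OCc9ccccc9)cc8)O6 | intermediate
49 | decabenzyl ether of the target, E-stilbene | C(c9ccccc9)Oc7ccc(/C=C/c5cc(OCc9ccccc9)cc6c5[C@@H](c3cc(OCc9ccccc9)cc4c3[C@H](c1cc(OCc9ccccc9)cc2c1[C@@H](c8cc(OCc9ccccc9)cc(OCc9ccccc9)c8)[C@H](c8ccc(OCc9ccccc9)cc8)O2)[C@@H](c8ccc(OCc9ccccc9)cc8)O4)[C@H](c8ccc(OCc9ccccc9)cc8)O6)cc7OCc9ccccc9 | intermediate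
50 | CNP0099535.1 | Oc1ccc([C@H]2Oc3cc(O)cc([C@@H]4c5c(/C=C/c6ccc(O)c(O)c6)cc(O)cc5O[C@H]4c4ccc(O)cc4)c3[C@@H]2c2cc(O)cc3c2[C@@H](c2cc(O)cc(O)c2)[C@H](c2ccc(O)cc2)O3)cc1 | target

Total step count: 29. Longest linear sequence: 26 steps (steps 4 to 29, from 10).

Steps most likely to fail

Step 9. The two benzylic ynol ethers may be consumed faster than the metallacycle forms. The possible causes are hydration at the Lewis-acidic cationic metal, [3,3] shift into the neighbouring arene, and retro-ene loss of ketene. Alternatively the hindered, donor-substituted silylalkyne may insert too slowly, so that oligomerisation takes over.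

The fallback gives up the silicon bridge and relies on steric regiocontrol in a bimolecular reaction. It sets out from 19 and 3 and returns at 23.
- Treatment of 3 with n-BuLi (2 equiv, −78 °C) and then MeOH should give benzyloxyethyne F1.
- Diyne 19, with its TBS ether still in place, would be combined with F1 under Cp*RuCl(cod) in 1,2-dichloroethane at rt.
- In this catalyst system the substituted diyne terminus (C4, bearing CH2OTBS) directs the substituent of a terminal alkyne into the meta position, here C6.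
- The product should be the 4-(silyloxymethyl)dihydrobenzofuran F2, already with C5–H.
- TBAF in THF then gives 23.

Step 13 (sister steps 5 and 21). Several processes may intervene:
- The hindered benzylic mesylate may ionise before oxidative addition.
- The allenylpalladium or allenylzinc may lose configuration through repeated attack of zerovalent palladium.
- The very bulky allenylzinc may add slowly and with poor anti selectivity.

The fallback replaces the transient zinc reagent by an isolable, configurationally stable boron reagent. It sets out from 25 and returns at 28.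
- Methyl chloroformate and pyridine should convert 25 into the stable propargylic methyl carbonate F3.
- Copper-catalysed anti SN2' borylation (CuOtBu, Xantphos, B2pin2, THF) should give the allenylboronate F4, which can be purified.
- Heating F4 with 13 in toluene should lead through a closed six-membered transition state, with the same net inversion and anti preference, to 28 after hydrolytic work-up.

Step 29. Ten cleavages must all go to completion while several side processes threaten: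
- The Lewis acid may ionise a benzylic C2–O1 bond.
- It may promote attack of C5 of unit B on the activated stilbene, closing a seven-membered ring.
- It may allow C-benzylation of freed resorcinol rings.
- Partly deprotected borates may precipitate.

The fallback removes the benzyl groups by hydrogenolysis before the alkene exists and ends with a fluoride step, so that no Lewis acid is used. It sets out from 47 and 9 and returns at 50.
- H2 over Pd/C in THF/MeOH should convert 47 into the octaphenol alcohol F5.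
- TBSCl and imidazole in DMF give the nona-TBS ether F6.
- Camphorsulfonic acid in MeOH/CH2Cl2 at 0 °C removes only the alkyl silyl ether to give the octa-TBS alcohol F7.
- MnO2 oxidises F7 to the octa-TBS aldehyde F8.
- In parallel, hydrogenolysis of 9 gives the catechol phosphonate F9, and silylation gives the bis-TBS phosphonate F10.
- Horner–Wadsworth–Emmons olefination of F8 with F10 (LiHMDS, THF) gives the deca-TBS stilbene F11.
- Et3N·3HF in THF at rt releases 50.

Further compounds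
F1 | step 9 | benzyloxyethyne | C#COCc1ccccc1
F2 | step 9 | (2R,3R)-6-(benzyloxy)-2-[4-(benzyloxy)phenyl]-3-[3,5-bis(benzyloxy)phenyl]-4-[(TBSO)methyl]-2,3-dihydrobenzofuran | CC(C)(C)[Si](C)(C)OCc1cc(OCc9ccccc9)cc2c1[C@@H](c8cc(OCc9ccccc9)cc(OCc9ccccc9)c8)[C@H](c8ccc(OCc9ccccc9)cc8)O2
F3 | step 13 | (S)-methyl carbonate of 25 | COC(=O)O[C@H](c1cc(OCc9ccccc9)cc2c1[C@@H](c8cc(OCc9ccccc9)cc(OCc9ccccc9)c8)[C@H](c8ccc(OCc9ccccc9)cc8)O2)C#CCO[Si](C)(C)C(C)(C)C
F4 | step 13 | allenylboronate [C]CH=C=C(CH2OTBS)Bpin | [H]C(c1cc(OCc9ccccc9)cc2c1[C@@H](c8cc(OCc9ccccc9)cc(OCc9ccccc9)c8)[C@H](c8ccc(OCc9ccccc9)cc8)O2)=[C@@]=C(B5OC(C)(C)C(C)(C)O5)CO[Si](C)(C)C(C)(C)C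
F5 | step 29 | octaphenol alcohol (47 without its eight benzyl groups) | OCc5cc(O)cc6c5[C@@H](c3cc(O)cc4c3[C@H](c1cc(O)cc2c1[C@@H](c8cc(O)cc(O)c8)[C@H](c8ccc(O)cc8)O2)[C@@H](c8ccc(O)cc8)O4)[C@H](c8ccc(O)cc8)O6
F6 | step 29 | nona-TBS ether of F5 | CC(C)(C)[Si](C)(C)OCc5cc(O[Si](C)(C)C(C)(C)C)cc6c5[C@@H](c3cc(O[Si](C)(C)C(C)(C)C)cc4c3[C@H](c1cc(O[Si](C)(C)C(C)(C)C)cc2c1[C@@H](c8cc(O[Si](C)(C)C(C)(C)C)cc(O[Si](C)(C)C(C)(C)C)c8)[C@H](c8ccc(O[Si](C)(C)C(C)(C)C)cc8)O2)[C@@H](c8ccc(O[Si](C)(C)C(C)(C)C)cc8)O4)[C@H](c8ccc(O[Si](C)(C)C(C)(C)C)cc8)O6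
F7 | step 29 | octa-TBS benzylic alcohol | OCc5cc(O[Si](C)(C)C(C)(C)C)cc6c5[C@@H](c3cc(O[Si](C)(C)C(C)(C)C)cc4c3[C@H](c1cc(O[Si](C)(C)C(C)(C)C)cc2c1[C@@H](c8cc(O[Si](C)(C)C(C)(C)C)cc(O[Si](C)(C)C(C)(C)C)c8)[C@H](c8ccc(O[Si](C)(C)C(C)(C)C)cc8)O2)[C@@H](c8ccc(O[Si](C)(C)C(C)(C)C)cc8)O4)[C@H](c8ccc(O[Si](C)(C)C(C)(C)C)cc8)O6
F8 | step 29 | octa-TBS aldehyde | O=Cc5cc(O[Si](C)(C)C(C)(C)C)cc6c5[C@@H](c3cc(O[Si](C)(C)C(C)(C)C)cc4c3[C@H](c1cc(O[Si](C)(C)C(C)(C)C)cc2c1[C@@H](c8cc(O[Si](C)(C)C(C)(C)C)cc(O[Si](C)(C)C(C)(C)C)c8)[C@H](c8ccc(O[Si](C)(C)C(C)(C)C)cc8)O2)[C@@H](c8ccc(O[Si](C)(C)C(C)(C)C)cc8)O4)[C@H](c8ccc(O[Si](C)(C)C(C)(C)C)cc8)O6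
F9 | step 29 | diethyl (3,4-dihydroxybenzyl)phosphonate | CCOP(=O)(Cc1ccc(O)c(O)c1)OCC
F10 | step 29 | diethyl [3,4-bis(TBSO)benzyl]phosphonate | CCOP(=O)(Cc1ccc(O[Si](C)(C)C(C)(C)C)c(O[Si](C)(C)C(C)(C)C)c1)OCC
F11 | step 29 | deca-TBS ether of the target, E-stilbene | CC(C)(C)[Si](C)(C)Oc7ccc(/C=C/c5cc(O[Si](C)(C)C(C)(C)C)cc6c5[C@@H](c3cc(O[Si](C)(C)C(C)(C)C)cc4c3[C@H](c1cc(O[Si](C)(C)C(C)(C)C)cc2c1[C@@H](c8cc(O[Si](C)(C)C(C)(C)C)cc(O[Si](C)(C)C(C)(C)C)c8)[C@H](c8ccc(O[Si](C)(C)C(C)(C)C)cc8)O2)[C@@H](c8ccc(O[Si](C)(C)C(C)(C)C)cc8)O4)[C@H](c8ccc(O[Si](C)(C)C(C)(C)C)cc8)O6)cc7O[Si](C)(C)C(C)(C)C
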